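**Retrosynthetic overview**
- Target ⇐ fluoride desilylation, then hydrogenolysis of the two phenol benzyl ethers.
- Tetrahydrofuran ring ⇐ 5-exo Williamson closure of a 1,4-diol (benzylic OH onto a primary tosylate, C2 retained) ⇐ LiAlH4 opening of a trisubstituted γ-lactone.
- Key C–C bond (ring C4 to the carbinol carbon) ⇐ intermolecular aldol of the lactone lithium enolate with O-benzylvanillin, trans to the C4 substituent of the lactone.
- Lactone ⇐ alkene cleavage and lactol oxidation of a pentenyl 1,3-diol ⇐ Evans syn-aldol of an N-pent-4-enoyl oxazolidinone with O-benzylvanillin (sets C2 and C3).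
- Ring order: γ-lactone first (steps 5–6), opened (step 9), then re-closed as the tetrahydrofuran (step 10); the lactone and the final ring contain the same five atoms.

Numbering used: tetrahydrofuran O1, C2 (aryl), C3 (CH2OH), C4 (carbinol side chain), C5. The target is 2R,3S,4R with an R carbinol carbon (ring all-trans); the three starting materials 1, 2 and 5 are assumed to be bought as such.

**Step 1**
Reactants: 1 (R)-4-benzyloxazolidin-2-one; 2 pent-4-enoyl chloride
Product: 4 (R)-4-benzyl-3-(pent-4-enoyl)oxazolidin-2-one, via lithium oxazolidinide 3 (not isolated)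
Conditions: n-BuLi (1.0 equiv), THF, −78 °C; then 2, −78 → 0 °C
Reagents that add atoms: none
Why: N-acylation of the lithiated oxazolidinone by the acid chloride is fast and clean, and no stereocentre is formed or touched.

**Step 2**
Reactants: 4 (R)-4-benzyl-3-(pent-4-enoyl)oxazolidin-2-one; 5 4-(benzyloxy)-3-methoxybenzaldehyde
Product: 7 (R)-4-benzyl-3-[(2R,3R)-2-allyl-3-[4-(benzyloxy)-3-methoxyphenyl]-3-hydroxypropanoyl]oxazolidin-2-one, via Z-dibutylboron enolate 6 (not isolated)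
Conditions: Bu2BOTf (1.1 equiv), i-Pr2NEt (1.2 equiv), CH2Cl2, 0 °C; then 5, −78 → 0 °C; pH 7 buffer, MeOH, 30% H2O2, 0 °C
Reagents that add atoms: none
Why: Evans syn-aldol; the Z-boron enolate reacts through a Zimmerman–Traxler chair on the face away from the auxiliary benzyl group, so the (R)-auxiliary gives the 2R,3R syn adduct, which sets the future C3 and C2 of the ring.

**Step 3**
Reactants: 7 (R)-4-benzyl-3-[(2R,3R)-2-allyl-3-[4-(benzyloxy)-3-methoxyphenyl]-3-hydroxypropanoyl]oxazolidin-2-one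
Product: 8 (1R,2S)-2-allyl-1-[4-(benzyloxy)-3-methoxyphenyl]propane-1,3-diol
Conditions: LiBH4, MeOH (1.5 equiv), THF, 0 °C
Reagents that add atoms: none
Why: Reductive cleavage of the N-acyl oxazolidinone gives the primary alcohol without epimerisation or retro-aldol, and the auxiliary is recovered (the descriptor changes from R to S only through CIP priorities).

**Step 4**
Reactants: 8 (1R,2S)-2-allyl-1-[4-(benzyloxy)-3-methoxyphenyl]propane-1,3-diol
Product: 9 (1R,2S)-1-[4-(benzyloxy)-3-methoxyphenyl]-2-{[(tert-butyldiphenylsilyl)oxy]methyl}pent-4-en-1-ol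
Conditions: TBDPSCl (1.05 equiv), imidazole, DMF, 0 °C
Reagents that add atoms: tert-butyl(chloro)diphenylsilane (TBDPSCl), CC(C)(C)[Si](Cl)(c1ccccc1)c1ccccc1
Why: Selective silylation; the bulky silyl chloride takes the primary hydroxyl and leaves the hindered benzylic hydroxyl free for lactol formation.

**Step 5**
Reactants: 9 (1R,2S)-1-[4-(benzyloxy)-3-methoxyphenyl]-2-{[(tert-butyldiphenylsilyl)oxy]methyl}pent-4-en-1-ol
Product: 11 (4S,5R)-5-[4-(benzyloxy)-3-methoxyphenyl]-4-{[(tert-butyldiphenylsilyl)oxy]methyl}tetrahydrofuran-2-ol (anomer mixture), via hydroxy aldehyde 10 (not isolated)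
Conditions: OsO4 (2 mol%), NaIO4 (4 equiv), 2,6-lutidine, dioxane/H2O 3:1, rt
Reagents that add atoms: sodium periodate (oxygen delivered through catalytic OsO4), [Na+].[O-]I(=O)(=O)=O
Why: Lemieux–Johnson cleavage of the terminal alkene gives the γ-hydroxy aldehyde, which closes at once to the five-membered lactol without touching the two existing stereocentres.

**Step 6**
Reactants: 11 (4S,5R)-5-[4-(benzyloxy)-3-methoxyphenyl]-4-{[(tert-butyldiphenylsilyl)oxy]methyl}tetrahydrofuran-2-ol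
Product: 12 (4S,5R)-5-[4-(benzyloxy)-3-methoxyphenyl]-4-{[(tert-butyldiphenylsilyl)oxy]methyl}dihydrofuran-2(3H)-one
Conditions: TEMPO (2,2,6,6-tetramethylpiperidin-1-oxyl, 10 mol%), PhI(OAc)2 (1.5 equiv), CH2Cl2, rt
Reagents that add atoms: none
Why: Oxoammonium-mediated oxidation of the lactol to the 4,5-trans lactone is mild, erases the anomeric mixture and leaves the silyl ether, benzyl ether and arene alone.

**Step 7**
Reactants: 12 (4S,5R)-5-[4-(benzyloxy)-3-methoxyphenyl]-4-{[(tert-butyldiphenylsilyl)oxy]methyl}dihydrofuran-2(3H)-one; 5 4-(benzyloxy)-3-methoxybenzaldehyde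
Product: 14 (3S,4S,5R)-5-[4-(benzyloxy)-3-methoxyphenyl]-3-{(R)-[4-(benzyloxy)-3-methoxyphenyl](hydroxy)methyl}-4-{[(tert-butyldiphenylsilyl)oxy]methyl}dihydrofuran-2(3H)-one, via lithium enolate 13 (not isolated)
Conditions: LiN(i-Pr)2 (LDA, 1.1 equiv), THF, −78 °C; then 5, −78 °C, 1 h; AcOH/THF quench at −78 °C; chromatography
Reagents that add atoms: none
Why: Intermolecular aldol addition; the enolate is attacked anti to the C4 silyloxymethyl group (3,4-trans), and the ring-locked E-enolate reacts through a Zimmerman–Traxler chair with the aryl group equatorial to favour the anti (R) carbinol, the minor syn epimer being removed by chromatography.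

**Step 8**
Reactants: 14 (3S,4S,5R)-5-[4-(benzyloxy)-3-methoxyphenyl]-3-{(R)-[4-(benzyloxy)-3-methoxyphenyl](hydroxy)methyl}-4-{[(tert-butyldiphenylsilyl)oxy]methyl}dihydrofuran-2(3H)-one
Product: 15 (3S,4S,5R)-5-[4-(benzyloxy)-3-methoxyphenyl]-3-{(R)-[4-(benzyloxy)-3-methoxyphenyl][(tert-butyldimethylsilyl)oxy]methyl}-4-{[(tert-butyldiphenylsilyl)oxy]methyl}dihydrofuran-2(3H)-one
Conditions: TBSOTf (1.3 equiv), 2,6-lutidine, CH2Cl2, −78 → 0 °C
Reagents that add atoms: tert-butyldimethylsilyl triflate (TBSOTf), CC(C)(C)[Si](C)(C)OS(=O)(=O)C(F)(F)F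
Why: Silylation under non-nucleophilic, weakly basic conditions blocks the aldol hydroxyl, so retro-aldol cannot occur in the hydride step and only one secondary hydroxyl competes in the later sulfonylation.

**Step 9**
Reactants: 15 (3S,4S,5R)-5-[4-(benzyloxy)-3-methoxyphenyl]-3-{(R)-[4-(benzyloxy)-3-methoxyphenyl][(tert-butyldimethylsilyl)oxy]methyl}-4-{[(tert-butyldiphenylsilyl)oxy]methyl}dihydrofuran-2(3H)-one
Product: 16 (1R,2S,3R)-1-[4-(benzyloxy)-3-methoxyphenyl]-3-{(R)-[4-(benzyloxy)-3-methoxyphenyl][(tert-butyldimethylsilyl)oxy]methyl}-2-{[(tert-butyldiphenylsilyl)oxy]methyl}butane-1,4-diol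
Conditions: LiAlH4 (1.5 equiv), THF, 0 °C; Fieser work-up
Reagents that add atoms: none
Why: Hydride reduction of the lactone gives the 1,4-diol (one primary, one benzylic secondary hydroxyl) with all four stereocentres untouched, and both silyl ethers survive at 0 °C.

**Step 10**
Reactants: 16 (1R,2S,3R)-1-[4-(benzyloxy)-3-methoxyphenyl]-3-{(R)-[4-(benzyloxy)-3-methoxyphenyl][(tert-butyldimethylsilyl)oxy]methyl}-2-{[(tert-butyldiphenylsilyl)oxy]methyl}butane-1,4-diol
Product: 18 {[(2R,3S,4R)-2-[4-(benzyloxy)-3-methoxyphenyl]-4-{(R)-[4-(benzyloxy)-3-methoxyphenyl][(tert-butyldimethylsilyl)oxy]methyl}tetrahydrofuran-3-yl]methoxy}(tert-butyl)diphenylsilane, via primary tosylate 17 (not isolated)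
Conditions: TsCl (1.2 equiv), pyridine, DMAP (4-(dimethylamino)pyridine, cat.), 0 °C → rt, then 50 °C
Reagents that add atoms: none
Why: The primary hydroxyl is sulfonylated selectively and the benzylic hydroxyl displaces the tosylate in a 5-exo-tet Williamson etherification; only the primary C–O bond is broken, so C2 keeps its R configuration, and no alkoxide is formed that could trigger silyl migration.

**Step 11**
Reactants: 18 {[(2R,3S,4R)-2-[4-(benzyloxy)-3-methoxyphenyl]-4-{(R)-[4-(benzyloxy)-3-methoxyphenyl][(tert-butyldimethylsilyl)oxy]methyl}tetrahydrofuran-3-yl]methoxy}(tert-butyl)diphenylsilane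
Product: 19 (R)-[4-(benzyloxy)-3-methoxyphenyl]{(3R,4S,5R)-5-[4-(benzyloxy)-3-methoxyphenyl]-4-(hydroxymethyl)tetrahydrofuran-3-yl}methanol
Conditions: TBAF (3 equiv), THF, rt
Reagents that add atoms: none
Why: Fluoride-driven desilylation removes both silyl ethers under non-acidic conditions, so neither benzylic C–O bond can ionise while the phenols are still benzylated.

**Step 12**
Reactants: 19 (R)-[4-(benzyloxy)-3-methoxyphenyl]{(3R,4S,5R)-5-[4-(benzyloxy)-3-methoxyphenyl]-4-(hydroxymethyl)tetrahydrofuran-3-yl}methanol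
Product: 20 (R)-(4-hydroxy-3-methoxyphenyl)[(3R,4S,5R)-5-(4-hydroxy-3-methoxyphenyl)-4-(hydroxymethyl)tetrahydrofuran-3-yl]methanol (target)
Conditions: H2 (1 atm), 10% Pd/C, EtOAc/MeOH, rt, stopped at full conversion
Reagents that add atoms: none
Why: Catalytic hydrogenolysis cleaves aryl benzyl ethers much faster than the ring benzylic ether or the benzylic alcohol under neutral conditions at 1 atm, so all four stereocentres are delivered unchanged.

**Compound list**
1 | (R)-4-benzyloxazolidin-2-one | O=C1N[C@H](Cc2ccccc2)CO1 | starting material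
2 | pent-4-enoyl chloride | C=CCCC(=O)Cl | starting material
3 | lithium (R)-4-benzyl-2-oxooxazolidin-3-ide | [Li]N1C(=O)OC[C@H]1Cc1ccccc1 | intermediate
4 | (R)-4-benzyl-3-(pent-4-enoyl)oxazolidin-2-one | C=CCCC(=O)N1C(=O)OC[C@H]1Cc1ccccc1 | intermediate
5 | 4-(benzyloxy)-3-methoxybenzaldehyde | COc1cc(C=O)ccc1OCc1ccccc1 | starting material
6 | (R)-4-benzyl-3-{(1Z)-1-[(dibutylboranyl)oxy]penta-1,4-dien-1-yl}oxazolidin-2-one | C=CC/C=C(\OB(CCCC)CCCC)N1C(=O)OC[C@H]1Cc1ccccc1 | intermediate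
7 | (R)-4-benzyl-3-[(2R,3R)-2-allyl-3-[4-(benzyloxy)-3-methoxyphenyl]-3-hydroxypropanoyl]oxazolidin-2-one | O[C@@H](c1ccc(OCc2ccccc2)c(OC)c1)[C@@H](CC=C)C(=O)N1C(=O)OC[C@H]1Cc1ccccc1 | intermediate
8 | (1R,2S)-2-allyl-1-[4-(benzyloxy)-3-methoxyphenyl]propane-1,3-diol | O[C@@H](c1ccc(OCc2ccccc2)c(OC)c1)[C@@H](CC=C)CO | intermediate
9 | (1R,2S)-1-[4-(benzyloxy)-3-methoxyphenyl]-2-{[(tert-butyldiphenylsilyl)oxy]methyl}pent-4-en-1-ol | O[C@@H](c1ccc(OCc2ccccc2)c(OC)c1)[C@@H](CC=C)CO[Si](c1ccccc1)(c1ccccc1)C(C)(C)C | intermediate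
10 | (3S,4R)-4-[4-(benzyloxy)-3-methoxyphenyl]-3-{[(tert-butyldiphenylsilyl)oxy]methyl}-4-hydroxybutanal | O[C@@H](c1ccc(OCc2ccccc2)c(OC)c1)[C@@H](CC=O)CO[Si](c1ccccc1)(c1ccccc1)C(C)(C)C | intermediate
11 | (4S,5R)-5-[4-(benzyloxy)-3-methoxyphenyl]-4-{[(tert-butyldiphenylsilyl)oxy]methyl}tetrahydrofuran-2-ol (anomer mixture) | C1C(O)O[C@@H](c2ccc(OCc3ccccc3)c(OC)c2)[C@@H]1CO[Si](c1ccccc1)(c1ccccc1)C(C)(C)C | intermediate
12 | (4S,5R)-5-[4-(benzyloxy)-3-methoxyphenyl]-4-{[(tert-butyldiphenylsilyl)oxy]methyl}dihydrofuran-2(3H)-one | C1C(=O)O[C@@H](c2ccc(OCc3ccccc3)c(OC)c2)[C@@H]1CO[Si](c1ccccc1)(c1ccccc1)C(C)(C)C | intermediate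
13 | lithium (4S,5R)-5-[4-(benzyloxy)-3-methoxyphenyl]-4-{[(tert-butyldiphenylsilyl)oxy]methyl}-4,5-dihydrofuran-2-olate | C1=C(O[Li])O[C@@H](c2ccc(OCc3ccccc3)c(OC)c2)[C@@H]1CO[Si](c1ccccc1)(c1ccccc1)C(C)(C)C | intermediate
14 | (3S,4S,5R)-5-[4-(benzyloxy)-3-methoxyphenyl]-3-{(R)-[4-(benzyloxy)-3-methoxyphenyl](hydroxy)methyl}-4-{[(tert-butyldiphenylsilyl)oxy]methyl}dihydrofuran-2(3H)-one | COc1cc([C@H](O)[C@H]2C(=O)O[C@@H](c3ccc(OCc4ccccc4)c(OC)c3)[C@@H]2CO[Si](c3ccccc3)(c3ccccc3)C(C)(C)C)ccc1OCc1ccccc1 | intermediate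
15 | (3S,4S,5R)-5-[4-(benzyloxy)-3-methoxyphenyl]-3-{(R)-[4-(benzyloxy)-3-methoxyphenyl][(tert-butyldimethylsilyl)oxy]methyl}-4-{[(tert-butyldiphenylsilyl)oxy]methyl}dihydrofuran-2(3H)-one | COc1cc([C@H](O[Si](C)(C)C(C)(C)C)[C@H]2C(=O)O[C@@H](c3ccc(OCc4ccccc4)c(OC)c3)[C@@H]2CO[Si](c3ccccc3)(c3ccccc3)C(C)(C)C)ccc1OCc1ccccc1 | intermediate
16 | (1R,2S,3R)-1-[4-(benzyloxy)-3-methoxyphenyl]-3-{(R)-[4-(benzyloxy)-3-methoxyphenyl][(tert-butyldimethylsilyl)oxy]methyl}-2-{[(tert-butyldiphenylsilyl)oxy]methyl}butane-1,4-diol | COc1cc([C@H](O[Si](C)(C)C(C)(C)C)[C@@H](CO)[C@@H](CO[Si](c2ccccc2)(c2ccccc2)C(C)(C)C)[C@@H](O)c2ccc(OCc3ccccc3)c(OC)c2)ccc1OCc1ccccc1 | intermediate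
17 | 4-O-(4-methylbenzenesulfonyl) derivative of 16 (primary tosylate) | COc1cc([C@H](O[Si](C)(C)C(C)(C)C)[C@@H](COS(=O)(=O)c2ccc(C)cc2)[C@@H](CO[Si](c2ccccc2)(c2ccccc2)C(C)(C)C)[C@@H](O)c2ccc(OCc3ccccc3)c(OC)c2)ccc1OCc1ccccc1 | intermediate
18 | {[(2R,3S,4R)-2-[4-(benzyloxy)-3-methoxyphenyl]-4-{(R)-[4-(benzyloxy)-3-methoxyphenyl][(tert-butyldimethylsilyl)oxy]methyl}tetrahydrofuran-3-yl]methoxy}(tert-butyl)diphenylsilane | COc1cc([C@H](O[Si](C)(C)C(C)(C)C)[C@H]2CO[C@@H](c3ccc(OCc4ccccc4)c(OC)c3)[C@@H]2CO[Si](c3ccccc3)(c3ccccc3)C(C)(C)C)ccc1OCc1ccccc1 | intermediate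
19 | (R)-[4-(benzyloxy)-3-methoxyphenyl]{(3R,4S,5R)-5-[4-(benzyloxy)-3-methoxyphenyl]-4-(hydroxymethyl)tetrahydrofuran-3-yl}methanol | COc1cc([C@H](O)[C@H]2CO[C@@H](c3ccc(OCc4ccccc4)c(OC)c3)[C@@H]2CO)ccc1OCc1ccccc1 | intermediate
20 | (R)-(4-hydroxy-3-methoxyphenyl)[(3R,4S,5R)-5-(4-hydroxy-3-methoxyphenyl)-4-(hydroxymethyl)tetrahydrofuran-3-yl]methanol | COc1cc([C@H](O)[C@H]2CO[C@@H](c3ccc(O)c(OC)c3)[C@@H]2CO)ccc1O | target

**Totals**
Total step count: 12. Longest linear sequence: 12 steps (from 1; fully linear, with aldehyde 5 used twice).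

**Three steps most likely to fail**

Step 7 (carbinol selectivity of the lactone aldol). The 3,4-trans sense is dependable, but lithium lactone enolates often give only modest anti:syn ratios with aromatic aldehydes, and the aldolate can revert. The fallback sets out from 14, taken as the unseparated mixture with its carbinol epimer, and replaces kinetic aldol control by ketone reduction. Dess–Martin periodinane (CH2Cl2, NaHCO3, 0 °C → rt) converges both epimers on (3S,4S,5R)-3-[4-(benzyloxy)-3-methoxybenzoyl]-5-[4-(benzyloxy)-3-methoxyphenyl]-4-{[(tert-butyldiphenylsilyl)oxy]methyl}dihydrofuran-2(3H)-one F1, whose C3 centre rests in the trans arrangement. Reduction with BH3·SMe2 and (S)-2-methyl-CBS-oxazaborolidine (THF, −20 °C) then delivers hydride under reagent control, with the aryl group as the large substituent. The same face is favoured by the Felkin–Anh model with the lactone carbonyl antiperiplanar to the hydride. This gives the R carbinol and comes back to the route at 14 as a single epimer.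

Step 10 (selective tosylation and ring closure). Sulfonylation of the benzylic hydroxyl, chloride displacement of the tosylate or slow closure of the hindered system could lower the yield. The fallback sets out from 15 and never opens the ring. DIBAL-H (CH2Cl2, −78 °C) reduces the lactone to (3S,4S,5R)-5-[4-(benzyloxy)-3-methoxyphenyl]-3-{(R)-[4-(benzyloxy)-3-methoxyphenyl][(tert-butyldimethylsilyl)oxy]methyl}-4-{[(tert-butyldiphenylsilyl)oxy]methyl}tetrahydrofuran-2-ol F2. Ionic reduction of the derived oxocarbenium ion with Et3SiH and BF3·OEt2 (CH2Cl2, −78 °C) removes the anomeric oxygen and comes back to the route at 18. Steps 9 and 10 are then skipped.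

Step 12 (hydrogenolysis next to two benzylic C–O bonds). Over-reduction of the free benzylic alcohol or of the ring benzylic ether is possible once the phenols are liberated. The fallback sets out from 18 and reverses the order of deprotection. Hydrogenolysis (H2, 10% Pd/C, EtOAc) is run while both oxygen functions are still silylated, so the bulky silyl ethers shield the two benzylic positions and no free benzylic alcohol is present. This gives 4-[(R)-[(tert-butyldimethylsilyl)oxy]{(3R,4S,5R)-4-{[(tert-butyldiphenylsilyl)oxy]methyl}-5-(4-hydroxy-3-methoxyphenyl)tetrahydrofuran-3-yl}methyl]-2-methoxyphenol F3. Desilylation with TBAF buffered with AcOH (THF, 0 °C → rt) then comes back to the route at 20.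

**Further compounds**
F1 | step 7 | (3S,4S,5R)-3-[4-(benzyloxy)-3-methoxybenzoyl]-5-[4-(benzyloxy)-3-methoxyphenyl]-4-{[(tert-butyldiphenylsilyl)oxy]methyl}dihydrofuran-2(3H)-one | COc1cc(C(=O)[C@H]2C(=O)O[C@@H](c3ccc(OCc4ccccc4)c(OC)c3)[C@@H]2CO[Si](c3ccccc3)(c3ccccc3)C(C)(C)C)ccc1OCc1ccccc1
F2 | step 10 | (3S,4S,5R)-5-[4-(benzyloxy)-3-methoxyphenyl]-3-{(R)-[4-(benzyloxy)-3-methoxyphenyl][(tert-butyldimethylsilyl)oxy]methyl}-4-{[(tert-butyldiphenylsilyl)oxy]methyl}tetrahydrofuran-2-ol (anomer mixture) | COc1cc([C@H](O[Si](C)(C)C(C)(C)C)[C@H]2C(O)O[C@@H](c3ccc(OCc4ccccc4)c(OC)c3)[C@@H]2CO[Si](c3ccccc3)(c3ccccc3)C(C)(C)C)ccc1OCc1ccccc1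
F3 | step 12 | 4-[(R)-[(tert-butyldimethylsilyl)oxy]{(3R,4S,5R)-4-{[(tert-butyldiphenylsilyl)oxy]methyl}-5-(4-hydroxy-3-methoxyphenyl)tetrahydrofuran-3-yl}methyl]-2-methoxyphenol | COc1cc([C@H](O[Si](C)(C)C(C)(C)C)[C@H]2CO[C@@H](c3ccc(O)c(OC)c3)[C@@H]2CO[Si](c3ccccc3)(c3ccccc3)C(C)(C)C)ccc1O
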